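**Retrosynthetic overview**
1. Last step is global desilylation (C2, C16). Before that, the 10-membered cis,cis-diene ring is closed by RCM (C3=C4) on a ring-A/lactone tetraene.
2. The γ-lactone and the C8 tertiary carbinol come from an intramolecular Zn-Reformatsky of a C7 α-bromopropionate onto the C8 ketone.
3. The C7–C8–C9 unit comes from Corey–Seebach coupling of a dithiane fragment (C7 carbinol, dienyl arm) with the C9 aldehyde of ring A.
4. Ring A is formed first by endo Diels–Alder of piperylene with a β,β-disubstituted enoyl oxazolidinone. It then passes through a bridged iodolactone (sets C12–O and masks C9), E2 elimination, directed epoxidation, and vinyl addition at C2.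
5. Ring order: cyclohexane (DA), temporary bicyclic lactone, γ-lactone (Reformatsky), 10-membered ring (RCM, last).

**Assumptions**
- Ethyl (E)-4-hydroxy-3-methylbut-2-enoate is treated as commercial.
- The (S)-benzyl auxiliary is assumed to give the shown absolute configuration; the (R)-auxiliary is used if the antipode forms.
- Me-CBS is used as the enantiomer that delivers C7 (S).

---

**Step 1**
Reactants: 1 ethyl (E)-4-hydroxy-3-methylbut-2-enoate
Product: 2 ethyl (E)-4-(TBSO)-3-methylbut-2-enoate
Conditions: TBSCl, imidazole, DMF, 0 °C→rt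
Reagents that add atoms: TBSCl, CC(C)(C)[Si](C)(C)Cl
Why: Silylation of the primary alcohol (protection) leaves the enoate untouched and keeps the E geometry (ester trans to CH2O).

**Step 2**
Reactants: 2
Product: 3 (E)-4-(TBSO)-3-methylbut-2-enoic acid
Conditions: LiOH·H2O, THF/H2O, rt
Reagents that add atoms: water/hydroxide, O
Why: Saponification; no stereocentre is involved.

**Step 3**
Reactants: 3; 4 (S)-4-benzyloxazolidin-2-one
Product: 5 N-enoyl oxazolidinone
Conditions: (a) PivCl, Et3N, THF, −20 °C; (b) Li salt of 4 (n-BuLi, THF, −78 °C)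
Reagents that add atoms: none
Why: Mixed-anhydride acylation installs the chiral auxiliary that will control the Diels–Alder face.

**Step 4**
Reactants: 5; 6 (E)-penta-1,3-diene
Product: 7 cycloadduct
Conditions: Et2AlCl, CH2Cl2/toluene, −78 °C→rt
Reagents that add atoms: none
Why: Lewis-acid-chelated endo Diels–Alder with "ortho" regiochemistry. The E-enoate puts C9 cis to the C1 methyl and trans to CH2OTBS. The E-diene plus endo approach puts the C11 methyl cis to C9. The auxiliary sets the absolute configuration at C10/C11/C1.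

**Step 5**
Reactants: 7
Product: 8 carboxylic acid (auxiliary 4 recovered)
Conditions: LiOH, H2O2, THF/H2O, 0 °C
Reagents that add atoms: water, O; hydrogen peroxide, OO
Why: LiOOH attacks the exocyclic imide carbonyl (standard Evans cleavage), so no stereocentre is touched.

**Step 6**
Reactants: 8
Product: 9 bridged iodolactone
Conditions: I2, NaHCO3, MeCN/H2O, 0 °C→rt
Reagents that add atoms: I2, II
Why: Iodolactonization (5-exo). The axial C9 carboxylate adds to C12 on its own (bottom) face and I+ adds anti to C13 (top). This sets C12–O down and C13–I up, and the bicyclic lactone masks C9.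

**Step 7**
Reactants: 9
Product: 10 unsaturated bridged lactone
Conditions: DBU, toluene, 110 °C
Reagents that add atoms: none
Why: E2 elimination of the axial iodide with the anti-periplanar C14 axial H gives the C13=C14 alkene; no stereocentre is affected.

**Step 8**
Reactants: 10
Product: 11 primary alcohol
Conditions: HF·pyridine, THF/pyridine, 0 °C→rt
Reagents that add atoms: none
Why: Desilylation frees the C2 hydroxyl, which will direct the epoxidation.

**Step 9**
Reactants: 11
Product: 12 epoxy alcohol (13,14-epoxide up)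
Conditions: VO(acac)2 (5 mol%), TBHP, CH2Cl2, 0 °C→rt
Reagents that add atoms: TBHP, CC(C)(C)OO
Why: Hydroxyl-directed epoxidation from the top face, anti to the lactone bridge, sets both epoxide carbons (C13, C14).

**Step 10**
Reactants: 12
Product: 13 aldehyde (C2)
Conditions: Dess–Martin periodinane, NaHCO3, CH2Cl2, rt
Reagents that add atoms: none
Why: Oxidation; the neopentyl aldehyde has no α-H, so nothing epimerizes.

**Step 11**
Reactants: 13
Product: 14 allylic alcohol (C2 S)
Conditions: CH2=CHMgBr, THF, −78 °C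
Reagents that add atoms: vinylmagnesium bromide, C=C[Mg]Br
Why: Grignard addition with Cram-chelate control (Mg bridges the aldehyde O and the syn epoxide O) sets C2.

**Step 12**
Reactants: 14
Product: 15 C2-TBS ether
Conditions: TBSOTf, 2,6-lutidine, CH2Cl2, −78 °C
Reagents that add atoms: TBSOTf, CC(C)(C)[Si](C)(C)OS(=O)(=O)C(F)(F)F
Why: Protects the C2 alcohol before the organolithium steps.

**Step 13**
Reactants: 15
Product: 16 lactol
Conditions: DIBAL-H (1.1 equiv), CH2Cl2, −78 °C
Reagents that add atoms: none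
Why: Partial reduction of the lactone unmasks C9 as a masked aldehyde with C12-O⁻ retained; the epoxide, alkene and silyl ether survive.

**Step 14**
Reactants: 17 but-2-yne-1,4-diol
Product: 18 4-(TBSO)but-2-yn-1-ol
Conditions: NaH (1 equiv), TBSCl, THF, 0 °C
Reagents that add atoms: TBSCl, CC(C)(C)[Si](C)(C)Cl
Why: Statistical mono-silylation.

**Step 15**
Reactants: 18
Product: 19 (Z)-3-iodo-4-(TBSO)but-2-en-1-ol
Conditions: Red-Al, THF, 0 °C; then I2, −78 °C
Reagents that add atoms: I2, II
Why: Trans-hydroalumination directed by the propargylic OH, then iodinolysis. This gives I at the carbon bearing CH2OTBS (future C5) and cis to CH2OH (future C7), which sets the C5=C6 geometry.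

**Step 16**
Reactants: 19
Product: 20 (Z)-3-iodo-4-(TBSO)but-2-enal
Conditions: MnO2, CH2Cl2, rt
Reagents that add atoms: none
Why: Selective oxidation of the allylic alcohol.

**Step 17**
Reactants: 20; 21 tributyl(vinyl)stannane
Product: 22 (2E)-4-(TBSO)-3-vinylbut-2-enal
Conditions: Pd2(dba)3, AsPh3, CuI, DMF, rt
Reagents that add atoms: none
Why: Stille coupling with retention installs C4=C3H2, cis to the CHO (C7) as required.

**Step 18**
Reactants: 22; 23 1,3-dithiane
Product: 24 racemic 2-(1-hydroxyallyl)dithiane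
Conditions: n-BuLi, THF, −30 °C (formation of 23-Li); then 22, −78 °C
Reagents that add atoms: none
Why: Corey–Seebach 1,2-addition of 2-lithio-1,3-dithiane (the C8 acyl-anion equivalent) to the enal; C7 is racemic here and is corrected in the next two steps.

**Step 19**
Reactants: 24
Product: 25 dienone
Conditions: Dess–Martin periodinane, CH2Cl2, rt
Reagents that add atoms: none
Why: Oxidation destroys the C7 stereochemistry so that it can be set by reagent control.

**Step 20**
Reactants: 25
Product: 26 (7S)-alcohol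
Conditions: Me-CBS (10 mol%, enantiomer giving (S)-26), BH3·SMe2, THF, −20 °C
Reagents that add atoms: none
Why: Corey–Bakshi–Shibata reduction; the catalyst faces the bulky dithianyl group versus the planar alkenyl group and sets C7 (S).

**Step 21**
Reactants: 26
Product: 27 C7-TES ether (fragment)
Conditions: TESCl, imidazole, DMF, rt
Reagents that add atoms: TESCl, CC[Si](CC)(CC)Cl
Why: Protects C7 as a silyl ether that is orthogonal to the TBS groups.

**Step 22**
Reactants: 16; 27
Product: 28 C9/C12 diol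
Conditions: 27 + n-BuLi (2.5 equiv), THF, −30 °C; add 16, −78→−20 °C
Reagents that add atoms: none
Why: Corey–Seebach addition of lithiated 27 to the aldehyde released from the lactol. The C12 lithium alkoxide, held 1,3-diaxial to the C9 aldehyde, templates a chelate so that attack occurs from the exo face, setting C9 (R); C7 remains (S).

**Step 23**
Reactants: 28
Product: 29 C9,C12-diacetate
Conditions: Ac2O, pyridine, DMAP, CH2Cl2, rt
Reagents that add atoms: Ac2O, CC(=O)OC(C)=O
Why: Installs the two target acetates (C9-OAc, C12-OAc) after all strongly basic steps are over.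

**Step 24**
Reactants: 29
Product: 30 C7 alcohol
Conditions: PPTS, MeOH/CH2Cl2, 0 °C
Reagents that add atoms: none
Why: TES is cleaved selectively over the TBS groups and acetates.

**Step 25**
Reactants: 30
Product: 31 C7 2-bromopropionate
Conditions: CH3CHBrCOBr, pyridine, DMAP, CH2Cl2, 0 °C
Reagents that add atoms: 2-bromopropionyl bromide, CC(Br)C(=O)Br
Why: Esterification installs C19/C17/C18; the racemic C–Br centre is lost on zinc insertion, so it does not matter.

**Step 26**
Reactants: 31
Product: 32 C8 ketone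
Conditions: MeI, CaCO3, MeCN/H2O, 50 °C
Reagents that add atoms: water, O
Why: Alkylative hydrolysis of the dithiane unmasks the C8 ketone under non-oxidizing conditions, so the diene and epoxide survive.

**Step 27**
Reactants: 32
Product: 33 lactone with C8-OH
Conditions: Zn dust, TMSCl, CuCl, THF, 50 °C (dilute)
Reagents that add atoms: none
Why: Intramolecular Reformatsky (5-exo aldol) through a Zn chelate. It closes the γ-lactone, forms the C8–C17 bond, and sets the C8 carbinol and C17 methyl relative to C7/C9 (trans-fused lactone).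

**Step 28**
Reactants: 33
Product: 34 bis-TBS macrocycle
Conditions: Hoveyda–Grubbs II (15 mol%), toluene, 1 mM, 80 °C
Reagents that add atoms: none
Why: Ring-closing metathesis of the C2 vinyl and C4 vinyl (diene) arms forms the cis C3=C4 bond, completing the cis,cis-diene 10-membered ring (ethylene lost). The trans-fused lactone and the 6-ring preorganize the chain.

**Step 29**
Reactants: 34
Product: 35 target
Conditions: HF·pyridine, pyridine/THF, 0 °C→rt
Reagents that add atoms: none
Why: Removes both TBS groups (C2-OH, C16-OH); the acetates, epoxide, lactone and diene survive buffered HF.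

---

**Compound list**

1 | ethyl (E)-4-hydroxy-3-methylbut-2-enoate | CCOC(=O)/C=C(/CO)C | starting material
2 | ethyl (E)-4-(TBSO)-3-methylbut-2-enoate | CCOC(=O)/C=C(/CO[Si](C)(C)C(C)(C)C)C | intermediate
3 | (E)-4-(TBSO)-3-methylbut-2-enoic acid | OC(=O)/C=C(/CO[Si](C)(C)C(C)(C)C)C | intermediate
4 | (S)-4-benzyloxazolidin-2-one | O=C1N[C@@H](Cc2ccccc2)CO1 | starting material
5 | (S)-4-benzyl-3-[(E)-4-(TBSO)-3-methylbut-2-enoyl]oxazolidin-2-one | O=C(/C=C(/CO[Si](C)(C)C(C)(C)C)C)N1[C@@H](Cc2ccccc2)COC1=O | intermediate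
6 | (E)-penta-1,3-diene | C/C=C/C=C | starting material
7 | endo Diels–Alder adduct (cyclohex-3-ene, C1-quaternary, N-acyl oxazolidinone) | O=C(N1[C@@H](Cc2ccccc2)COC1=O)[C@H]1[C@@H](C)C=CC[C@]1(C)CO[Si](C)(C)C(C)(C)C | intermediate
8 | cyclohexene carboxylic acid | OC(=O)[C@H]1[C@@H](C)C=CC[C@]1(C)CO[Si](C)(C)C(C)(C)C | intermediate
9 | bridged iodolactone (6-oxabicyclo[3.2.1]octan-7-one, I up) | O=C1O[C@H]2[C@H](I)C[C@](C)(CO[Si](C)(C)C(C)(C)C)[C@@H]1[C@H]2C | intermediate
10 | bridged lactone, C13=C14 alkene | O=C1O[C@H]2C=C[C@](C)(CO[Si](C)(C)C(C)(C)C)[C@@H]1[C@H]2C | intermediate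
11 | hydroxymethyl lactone (C2-OH) | O=C1O[C@H]2C=C[C@](C)(CO)[C@@H]1[C@H]2C | intermediate
12 | epoxy alcohol lactone | O=C1O[C@H]2[C@@H]3O[C@@H]3[C@](C)(CO)[C@@H]1[C@H]2C | intermediate
13 | epoxy aldehyde lactone | O=C1O[C@H]2[C@@H]3O[C@@H]3[C@](C)(C=O)[C@@H]1[C@H]2C | intermediate
14 | C2 vinyl carbinol lactone | O=C1O[C@H]2[C@@H]3O[C@@H]3[C@](C)([C@@H](O)C=C)[C@@H]1[C@H]2C | intermediate
15 | C2-OTBS vinyl lactone | O=C1O[C@H]2[C@@H]3O[C@@H]3[C@](C)([C@@H](O[Si](C)(C)C(C)(C)C)C=C)[C@@H]1[C@H]2C | intermediate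
16 | lactol (C9 anomeric, unspecified) | OC1O[C@H]2[C@@H]3O[C@@H]3[C@](C)([C@@H](O[Si](C)(C)C(C)(C)C)C=C)[C@@H]1[C@H]2C | intermediate
17 | but-2-yne-1,4-diol | OCC#CCO | starting material
18 | 4-(TBSO)but-2-yn-1-ol | OCC#CCO[Si](C)(C)C(C)(C)C | intermediate
19 | (Z)-3-iodo-4-(TBSO)but-2-en-1-ol | OC/C=C(\I)CO[Si](C)(C)C(C)(C)C | intermediate
20 | (Z)-3-iodo-4-(TBSO)but-2-enal | O=C/C=C(\I)CO[Si](C)(C)C(C)(C)C | intermediate
21 | tributyl(vinyl)stannane | C=C[Sn](CCCC)(CCCC)CCCC | starting material
22 | (2E)-4-(TBSO)-3-vinylbut-2-enal | O=C/C=C(\C=C)CO[Si](C)(C)C(C)(C)C | intermediate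
23 | 1,3-dithiane | C1CSCSC1 | starting material
24 | racemic dithianyl dienyl carbinol | S1CCCSC1C(O)/C=C(\C=C)CO[Si](C)(C)C(C)(C)C | intermediate
25 | dithianyl dienone | S1CCCSC1C(=O)/C=C(\C=C)CO[Si](C)(C)C(C)(C)C | intermediate
26 | (S)-dithianyl dienyl carbinol | S1CCCSC1[C@@H](O)/C=C(\C=C)CO[Si](C)(C)C(C)(C)C | intermediate
27 | C7-OTES dithiane fragment | S1CCCSC1[C@@H](O[Si](CC)(CC)CC)/C=C(\C=C)CO[Si](C)(C)C(C)(C)C | intermediate
28 | C9/C12 diol dithiane | S1CCCSC1([C@@H](O[Si](CC)(CC)CC)/C=C(CO[Si](C)(C)C(C)(C)C)\C=C)[C@H](O)[C@H]1[C@@H](C)[C@@H](O)[C@@H]2O[C@@H]2[C@]1(C)[C@@H](O[Si](C)(C)C(C)(C)C)C=C | intermediate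
29 | C9,C12-diacetate | S1CCCSC1([C@@H](O[Si](CC)(CC)CC)/C=C(CO[Si](C)(C)C(C)(C)C)\C=C)[C@H](OC(C)=O)[C@H]1[C@@H](C)[C@@H](OC(C)=O)[C@@H]2O[C@@H]2[C@]1(C)[C@@H](O[Si](C)(C)C(C)(C)C)C=C | intermediate
30 | C7 alcohol | S1CCCSC1([C@@H](O)/C=C(CO[Si](C)(C)C(C)(C)C)\C=C)[C@H](OC(C)=O)[C@H]1[C@@H](C)[C@@H](OC(C)=O)[C@@H]2O[C@@H]2[C@]1(C)[C@@H](O[Si](C)(C)C(C)(C)C)C=C | intermediate
31 | C7 2-bromopropionate | S1CCCSC1([C@@H](OC(=O)C(C)Br)/C=C(CO[Si](C)(C)C(C)(C)C)\C=C)[C@H](OC(C)=O)[C@H]1[C@@H](C)[C@@H](OC(C)=O)[C@@H]2O[C@@H]2[C@]1(C)[C@@H](O[Si](C)(C)C(C)(C)C)C=C | intermediate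
32 | C8 ketone bromoester | O=C([C@@H](OC(=O)C(C)Br)/C=C(CO[Si](C)(C)C(C)(C)C)\C=C)[C@H](OC(C)=O)[C@H]1[C@@H](C)[C@@H](OC(C)=O)[C@@H]2O[C@@H]2[C@]1(C)[C@@H](O[Si](C)(C)C(C)(C)C)C=C | intermediate
33 | lactone, C8-OH, acyclic tetraene | CC(=O)O[C@@H]1[C@H](C)[C@H]([C@@H](OC(C)=O)[C@@]2(O)[C@H](/C=C(CO[Si](C)(C)C(C)(C)C)\C=C)OC(=O)[C@@H]2C)[C@@](C)([C@@H](O[Si](C)(C)C(C)(C)C)C=C)[C@H]2O[C@@H]12 | intermediate
34 | bis-TBS macrocycle | CC(=O)O[C@@H]1[C@H](C)[C@@H]2[C@@H](OC(C)=O)[C@@]3(O)[C@H](/C=C(CO[Si](C)(C)C(C)(C)C)\C=C/[C@H](O[Si](C)(C)C(C)(C)C)[C@@]2(C)[C@H]2O[C@@H]12)OC(=O)[C@@H]3C | intermediate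
35 | target | CC(=O)O[C@@H]1[C@H](C)[C@@H]2[C@@H](OC(C)=O)[C@@]3(O)[C@H](/C=C(CO)\C=C/[C@H](O)[C@@]2(C)[C@H]2O[C@@H]12)OC(=O)[C@@H]3C | target

**Total steps:** 29 (21 in the main branch plus 8 in the dithiane branch). **Longest linear sequence:** 21 steps (1→2→3→5→7→8→…→16→28→29→30→31→32→33→34→35).

**Three steps most likely to fail, with fallbacks**
1. **Step 28 (macro-RCM to the 10-membered cis,cis-diene).** Fallback: change the bond-forming strategy to an intramolecular Nozaki–Hiyama–Kishi closure (CrCl2/NiCl2) between a C2 aldehyde and a Z-dienyl iodide at C3. This requires re-routing C2–C3 formation to the macrocyclization, with C2 set by ring control or a later ketone reduction.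
2. **Step 27 (Zn-Reformatsky).** The α-acetoxy ketone may be reduced, or C8/C17 may come out with the wrong configuration. Fallback: prepare the lactone by reagent-controlled chemistry. Add an Evans propionyl-oxazolidinone boron enolate to the C8 ketone intermolecularly (auxiliary-controlled aldol), then lactonize onto C7-OH under acid.
3. **Step 22 (dithiane coupling; C9 configuration and hindered partners).** Fallback: open the lactone as a Weinreb amide instead of the lactol, add lithiated 27 to give the C9 ketone, then reduce it with reagent control (Zn(BH4)2 chelation or (S)-CBS) to set C9 (R) independently of the ring-A chelate.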